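**Retrosynthetic overview**
1. Target ⇒ tert-butyl ester 16 ⇒ Wittig disconnection of C13=C14 ⇒ α-acetoxy ketone 14 ⇒ decarboxylation and Michael disconnection of C9–C11 ⇒ bicyclic enone β-keto ester 8 plus acetoxymethyl vinyl ketone (from 10, made by alkyne hydration).
2. 8 ⇒ saturated trans-decalin β-keto ester 5 (C6=C7 by selenoxide elimination) ⇒ 1,3 O→C shift ⇒ oxadecalin 4.
3. Key disconnection: the C10–O bond of 4 ⇒ achiral β-keto ester 3, by catalytic enantioselective protonation/oxa-cyclisation that sets C5 and hence the absolute configuration.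
4. 3 ⇒ dihydro-β-ionone 1 + diallyl carbonate 2.
5. Ring order: ring A is bought; the pyran ring (C–O) is formed first; it is then converted into carbocyclic ring B.

Assumption: labdane-type locants are used in the explanations (C9 = C1, C8 = C2, C5 = C4a, C10 = C8a of the naphthalenone; side chain C11–C16); the given SMILES is read as (1S,4aR,8aR), 2E.

**Step 1**
Reactants: 1 dihydro-β-ionone [4-(2,6,6-trimethylcyclohex-1-en-1-yl)butan-2-one]; 2 diallyl carbonate
Product: 3 allyl 3-oxo-5-(2,6,6-trimethylcyclohex-1-en-1-yl)pentanoate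
Conditions: NaH (2.5 equiv), THF, reflux; then aq. HCl
Reagents that add atoms: none
Why: Claisen-type C-acylation of the methyl-ketone enolate by the carbonate, driven by formation of the β-keto ester sodium enolate; acylation occurs at the methyl terminus and no stereocentre is formed.

**Step 2**
Reactants: 3 allyl 3-oxo-5-(2,6,6-trimethylcyclohex-1-en-1-yl)pentanoate
Product: 4 allyl (2E)-[(4aR,8aR)-5,5,8a-trimethyloctahydro-2H-chromen-2-ylidene]acetate
Conditions: confined chiral imidodiphosphorimidate (IDPi) Brønsted acid (5 mol %, enantiomer chosen to give 4aR), CHCl3, −40 °C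
Reagents that add atoms: none
Why: Proposed new method: the confined chiral acid protonates the tetrasubstituted ring alkene of achiral 3 at C5 on one enantiotopic face while the hydrogen-bonded keto/enol oxygen captures the developing tertiary C10 cation, and loss of the acidic C9–H gives the vinylogous carbonate, so the C10–O bond, the pyran ring and the C5 stereocentre (kept to the target) are set in one catalytic enantioselective step; the closest known reaction types are chiral-acid-catalysed asymmetric intramolecular hydroalkoxylation of unactivated alkenes and oxygen-terminated protonative polyene cyclisation, neither shown for a tetrasubstituted cycloalkene with a β-keto ester oxygen as the terminator.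

**Step 3**
Reactants: 4 allyl (2E)-[(4aR,8aR)-5,5,8a-trimethyloctahydro-2H-chromen-2-ylidene]acetate
Product: 5 allyl (1S,4aR,8aR)-5,5,8a-trimethyl-2-oxodecahydronaphthalene-1-carboxylate
Conditions: SnCl4 (1.2 equiv), CH2Cl2, −78 → −30 °C; aq. NaHCO3
Reagents that add atoms: none
Why: Lewis-acid-promoted 1,3 O→C shift (ionisation of the tertiary C10–O bond to a cation/tin-enolate pair and recombination at C9, the thermodynamic mode of β-keto ester cation cyclisations); the C5 stereocentre from step 2 directs C9 to the face of C10 that gives the trans-decalin (C10 = R), and C9 settles equatorial by enolisation.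

**Step 4**
Reactants: 5 allyl (1S,4aR,8aR)-5,5,8a-trimethyl-2-oxodecahydronaphthalene-1-carboxylate
Product: 8 allyl (1S,4aR,8aR)-5,5,8a-trimethyl-2-oxo-1,2,4a,5,6,7,8,8a-octahydronaphthalene-1-carboxylate, via 3-phenylselanyl keto ester 6 (not isolated), via selenoxide 7 (not isolated)
Conditions: LDA (2.2 equiv), THF, −78 → 0 °C; PhSeBr (1.0 equiv), −78 °C; AcOH; then 30% H2O2, pyridine, CH2Cl2, 0 °C → rt
Reagents that add atoms: none
Why: The β-keto ester dianion reacts with PhSeBr at its γ-carbon (C7), and selenoxide syn-elimination then gives the C6=C7 enone; C5 and C10 are not touched.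

**Step 5**
Reactants: 9 but-2-yne-1,4-diyl diacetate
Product: 10 2-oxobutane-1,4-diyl diacetate
Conditions: Ph3PAuCl/AgOTf (2 mol %), 1,4-dioxane/H2O, 60 °C
Reagents that add atoms: water, O
Why: Au(I)-catalysed alkyne hydration assisted by the propargylic acetate; the alkyne is symmetrical, so only one ketone can form.

**Step 6**
Reactants: 8 allyl (1S,4aR,8aR)-5,5,8a-trimethyl-2-oxo-1,2,4a,5,6,7,8,8a-octahydronaphthalene-1-carboxylate; 10 2-oxobutane-1,4-diyl diacetate
Product: 12 allyl (1S,4aR,8aR)-1-[4-(acetyloxy)-3-oxobutyl]-5,5,8a-trimethyl-2-oxo-1,2,4a,5,6,7,8,8a-octahydronaphthalene-1-carboxylate, via acetoxymethyl vinyl ketone 11 (not isolated)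
Conditions: Et3N (3 equiv), DBU (10 mol %), MeCN, 0 °C → rt
Reagents that add atoms: none
Why: Base-induced β-elimination of acetic acid from 10 releases the vinyl ketone in situ, and the doubly activated C9 of 8 adds to it in a Michael addition (expected anti to the axial angular methyl); the C9 configuration formed here is irrelevant because it is re-set in step 7.

**Step 7**
Reactants: 12 allyl (1S,4aR,8aR)-1-[4-(acetyloxy)-3-oxobutyl]-5,5,8a-trimethyl-2-oxo-1,2,4a,5,6,7,8,8a-octahydronaphthalene-1-carboxylate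
Product: 14 4-[(1S,4aR,8aR)-5,5,8a-trimethyl-2-oxo-1,2,4a,5,6,7,8,8a-octahydronaphthalen-1-yl]-2-oxobutyl acetate, via beta-keto acid 13 (not isolated)
Conditions: Pd(OAc)2 (5 mol %), PPh3 (10 mol %), HCO2H (2 equiv), Et3N (2.5 equiv), THF, rt
Reagents that add atoms: none
Why: Tsuji Pd-catalysed deallylation–decarboxylation with formate as the hydride source, run before any allylic acetate is present; protonation and Et3N equilibration at C9 give the thermodynamic epimer with the side chain equatorial and H-9 anti to the C10 methyl (1S).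

**Step 8**
Reactants: 14 4-[(1S,4aR,8aR)-5,5,8a-trimethyl-2-oxo-1,2,4a,5,6,7,8,8a-octahydronaphthalen-1-yl]-2-oxobutyl acetate; 15 tert-butyl (triphenylphosphoranylidene)acetate
Product: 16 tert-butyl (2E)-3-[(acetyloxy)methyl]-5-[(1S,4aR,8aR)-5,5,8a-trimethyl-2-oxo-1,2,4a,5,6,7,8,8a-octahydronaphthalen-1-yl]pent-2-enoate
Conditions: 15 (1.5 equiv), toluene, 90 °C
Reagents that add atoms: none
Why: Wittig olefination with a stabilised ylide, chemoselective for the unhindered α-acetoxy ketone over the hindered ring enone; α-oxygenated ketones place the CH2OAc group trans to the ester, which is the required 2E geometry (the minor 2Z isomer is removed by chromatography).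

**Step 9**
Reactants: 16 tert-butyl (2E)-3-[(acetyloxy)methyl]-5-[(1S,4aR,8aR)-5,5,8a-trimethyl-2-oxo-1,2,4a,5,6,7,8,8a-octahydronaphthalen-1-yl]pent-2-enoate
Product: 17 (2E)-3-[(acetyloxy)methyl]-5-[(1S,4aR,8aR)-5,5,8a-trimethyl-2-oxo-1,2,4a,5,6,7,8,8a-octahydronaphthalen-1-yl]pent-2-enoic acid
Conditions: TFA/CH2Cl2 1:4, 0 °C → rt
Reagents that add atoms: none
Why: Acidolysis of the tert-butyl ester (E1 loss of isobutene); the acetate, the enone, the alkene geometry and all three stereocentres are stable to TFA.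

**Compound list**
1 | dihydro-β-ionone, 4-(2,6,6-trimethylcyclohex-1-en-1-yl)butan-2-one | CC(=O)CCC1=C(C)CCCC1(C)C | starting material
2 | diallyl carbonate | C=CCOC(=O)OCC=C | starting material
3 | allyl 3-oxo-5-(2,6,6-trimethylcyclohex-1-en-1-yl)pentanoate | C=CCOC(=O)CC(=O)CCC1=C(C)CCCC1(C)C | intermediate
4 | allyl (2E)-[(4aR,8aR)-5,5,8a-trimethyloctahydro-2H-chromen-2-ylidene]acetate | C=CCOC(=O)/C=C1\CC[C@@H]2C(C)(C)CCC[C@@]2(C)O1 | intermediate
5 | allyl (1S,4aR,8aR)-5,5,8a-trimethyl-2-oxodecahydronaphthalene-1-carboxylate | C=CCOC(=O)[C@@H]1C(=O)CC[C@@H]2C(C)(C)CCC[C@@]12C | intermediate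
6 | allyl (1S,4aR,8aR)-5,5,8a-trimethyl-2-oxo-3-(phenylselanyl)decahydronaphthalene-1-carboxylate (C3 epimers) | C=CCOC(=O)[C@@H]1C(=O)C([Se]c3ccccc3)C[C@@H]2C(C)(C)CCC[C@@]12C | intermediate (not isolated)
7 | selenoxide of 6, allyl (1S,4aR,8aR)-3-(benzeneseleninyl)-5,5,8a-trimethyl-2-oxodecahydronaphthalene-1-carboxylate | C=CCOC(=O)[C@@H]1C(=O)C([Se](=O)c3ccccc3)C[C@@H]2C(C)(C)CCC[C@@]12C | intermediate (not isolated)
8 | allyl (1S,4aR,8aR)-5,5,8a-trimethyl-2-oxo-1,2,4a,5,6,7,8,8a-octahydronaphthalene-1-carboxylate | C=CCOC(=O)[C@@H]1C(=O)C=C[C@@H]2C(C)(C)CCC[C@@]12C | intermediate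
9 | but-2-yne-1,4-diyl diacetate | CC(=O)OCC#CCOC(C)=O | starting material
10 | 2-oxobutane-1,4-diyl diacetate | CC(=O)OCCC(=O)COC(C)=O | intermediate
11 | acetoxymethyl vinyl ketone, 2-oxobut-3-en-1-yl acetate | C=CC(=O)COC(C)=O | intermediate (not isolated)
12 | allyl (1S,4aR,8aR)-1-[4-(acetyloxy)-3-oxobutyl]-5,5,8a-trimethyl-2-oxo-1,2,4a,5,6,7,8,8a-octahydronaphthalene-1-carboxylate | C=CCOC(=O)[C@]1(CCC(=O)COC(C)=O)C(=O)C=C[C@@H]2C(C)(C)CCC[C@@]12C | intermediate
13 | (1S,4aR,8aR)-1-[4-(acetyloxy)-3-oxobutyl]-5,5,8a-trimethyl-2-oxo-1,2,4a,5,6,7,8,8a-octahydronaphthalene-1-carboxylic acid | OC(=O)[C@]1(CCC(=O)COC(C)=O)C(=O)C=C[C@@H]2C(C)(C)CCC[C@@]12C | intermediate (not isolated)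
14 | 4-[(1S,4aR,8aR)-5,5,8a-trimethyl-2-oxo-1,2,4a,5,6,7,8,8a-octahydronaphthalen-1-yl]-2-oxobutyl acetate | CC(=O)OCC(=O)CC[C@@H]1C(=O)C=C[C@@H]2C(C)(C)CCC[C@@]12C | intermediate
15 | tert-butyl (triphenylphosphoranylidene)acetate | CC(C)(C)OC(=O)C=P(c1ccccc1)(c1ccccc1)c1ccccc1 | starting material
16 | tert-butyl (2E)-3-[(acetyloxy)methyl]-5-[(1S,4aR,8aR)-5,5,8a-trimethyl-2-oxo-1,2,4a,5,6,7,8,8a-octahydronaphthalen-1-yl]pent-2-enoate | CC(=O)OC/C(=C/C(=O)OC(C)(C)C)CC[C@@H]1C(=O)C=C[C@@H]2C(C)(C)CCC[C@@]12C | intermediate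
17 | (2E)-3-[(acetyloxy)methyl]-5-[(1S,4aR,8aR)-5,5,8a-trimethyl-2-oxo-1,2,4a,5,6,7,8,8a-octahydronaphthalen-1-yl]pent-2-enoic acid | CC(=O)OC/C(=C/C(=O)O)CC[C@@H]1C(=O)C=C[C@@H]2C(C)(C)CCC[C@@]12C | target

**Step count**
Total steps: 9 (steps 1–9, step 5 being a one-step side branch). Longest linear sequence: 8 (steps 1, 2, 3, 4, 6, 7, 8, 9).

**Three steps most likely to fail**

Step 2 (the proposed new enantioselective oxa-cyclisation; risk: low conversion or low ee on a tetrasubstituted alkene). Fallback with known chemistry, buying the C5 stereocentre instead of making it: the fallback sets out from 2 and comes back to the route at 5. Purchased (R)-α-ionone F1 is reduced at its conjugated C=C (Stryker-type copper hydride conjugate reduction) to (R)-dihydro-α-ionone F2. F2 is carboxylated with 2 and NaH as in step 1 to allyl 3-oxo-5-[(1R)-2,6,6-trimethylcyclohex-2-en-1-yl]pentanoate F3. F3 is cyclised with SnCl4 in CH2Cl2 (alkene-initiated cation cyclisation of a β-keto ester; the ring alkene is protonated at C1 and C9 closes onto C10 under control of the existing C5 centre) to give 5 directly, so steps 1–3 are replaced.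

Step 3 (risk: the C10 cation loses H-5 and erodes the ee, or the vinylogous carbonate does not rearrange cleanly). Fallback by resolution, which does not depend on a cation next to a stereogenic C–H: it sets out from 3 and comes back at 5. Direct SnCl4 cyclisation of 3 gives the racemic trans β-keto ester, that is 5 together with its mirror image allyl (1R,4aS,8aS)-5,5,8a-trimethyl-2-oxodecahydronaphthalene-1-carboxylate F4. Condensation with (S)-1-phenylethylamine (cat. AcOH, toluene, water removal) gives the diastereomeric enamino esters allyl (4aR,8aR)-5,5,8a-trimethyl-2-{[(1S)-1-phenylethyl]amino}-3,4,4a,5,6,7,8,8a-octahydronaphthalene-1-carboxylate F5 and its (4aS,8aS) diastereomer F6. These are separated by crystallisation or chromatography, and F5 is hydrolysed with aqueous acetic acid to 5.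

Step 6 (risk: the vinyl ketone polymerises, or the hindered C9 adds slowly and a second intramolecular Michael or aldol reaction follows). Fallback replacing the Michael addition by alkylation and alkyne hydration: it sets out from 8 and comes back at 12. C-Alkylation of 8 with excess 1,4-dichlorobut-2-yne (K2CO3, cat. NaI, acetone) gives allyl (1S,4aR,8aR)-1-(4-chlorobut-2-yn-1-yl)-5,5,8a-trimethyl-2-oxo-1,2,4a,5,6,7,8,8a-octahydronaphthalene-1-carboxylate F7. KOAc in DMF converts F7 into the propargylic acetate allyl (1S,4aR,8aR)-1-[4-(acetyloxy)but-2-yn-1-yl]-5,5,8a-trimethyl-2-oxo-1,2,4a,5,6,7,8,8a-octahydronaphthalene-1-carboxylate F8. Au(I)-catalysed, acetate-assisted hydration of F8 places the ketone next to the CH2OAc group and gives 12; step 5 is then not needed.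

**Further compounds**
F1 | step 2 | (R)-α-ionone (purchased) | CC(=O)/C=C/[C@H]1C(C)=CCCC1(C)C
F2 | step 2 | (R)-dihydro-α-ionone, 4-[(1R)-2,6,6-trimethylcyclohex-2-en-1-yl]butan-2-one | CC(=O)CC[C@H]1C(C)=CCCC1(C)C
F3 | step 2 | allyl 3-oxo-5-[(1R)-2,6,6-trimethylcyclohex-2-en-1-yl]pentanoate | C=CCOC(=O)CC(=O)CC[C@H]1C(C)=CCCC1(C)C
F4 | step 3 | allyl (1R,4aS,8aS)-5,5,8a-trimethyl-2-oxodecahydronaphthalene-1-carboxylate | C=CCOC(=O)[C@H]1C(=O)CC[C@H]2C(C)(C)CCC[C@]12C
F5 | step 3 | allyl (4aR,8aR)-5,5,8a-trimethyl-2-{[(1S)-1-phenylethyl]amino}-3,4,4a,5,6,7,8,8a-octahydronaphthalene-1-carboxylate | C=CCOC(=O)C1=C(N[C@@H](C)c3ccccc3)CC[C@@H]2C(C)(C)CCC[C@@]12C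
F6 | step 3 | allyl (4aS,8aS)-5,5,8a-trimethyl-2-{[(1S)-1-phenylethyl]amino}-3,4,4a,5,6,7,8,8a-octahydronaphthalene-1-carboxylate | C=CCOC(=O)C1=C(N[C@@H](C)c3ccccc3)CC[C@H]2C(C)(C)CCC[C@]12C
F7 | step 6 | allyl (1S,4aR,8aR)-1-(4-chlorobut-2-yn-1-yl)-5,5,8a-trimethyl-2-oxo-1,2,4a,5,6,7,8,8a-octahydronaphthalene-1-carboxylate | C=CCOC(=O)[C@]1(CC#CCCl)C(=O)C=C[C@@H]2C(C)(C)CCC[C@@]12C
F8 | step 6 | allyl (1S,4aR,8aR)-1-[4-(acetyloxy)but-2-yn-1-yl]-5,5,8a-trimethyl-2-oxo-1,2,4a,5,6,7,8,8a-octahydronaphthalene-1-carboxylate | C=CCOC(=O)[C@]1(CC#CCOC(C)=O)C(=O)C=C[C@@H]2C(C)(C)CCC[C@@]12C
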